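**Plan**

- Retrosynthesis: the twelve O–CH3 bonds are cut first. Next comes the diaryl ether bond between the oxygen on C1 of ring C and C6 of ring B, then the two biaryl bonds C3(ring C)–C1'(ring D) and C5(ring C)–C1'(ring E). The AB fragment is cut at the ether bond from the ring B oxygen to C1 of ring A.
- Enabling feature: ring C bears oxygen on C1, C2, C4 and C6 and the aryl rings D and E on C3 and C5. This is the pattern of 2,6-dimethoxy-1,4-benzoquinone (carbonyls at C1 and C4, methoxy groups at C2 and C6) substituted at its only two C–H carbons, so both biaryl bonds can come from addition of nucleophilic 1,3,5-trimethoxybenzene to the quinone with reoxidation.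
- Forward: no ring is constructed; all five benzene rings are bought. Step 1 joins D and E to C, steps 2–4 build the AB bromide from 5-bromovanillin, step 5 takes ring C to the hydroquinone, step 6 joins AB to the exposed C1 hydroxyl, and step 7 frees the thirteen phenols.
- Stereochemistry: none to set. The target has no stereocentre, and each biaryl axis carries a symmetric 2,4,6-trioxygenated ring.

Key step: step 1

Remark: ring C is numbered throughout as in the quinone (C1 and C4 carry the carbonyl oxygens, C2 and C6 the methoxy groups, C3 and C5 the aryl rings).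

**Step 1**
Reactants: 1 2,6-dimethoxy-1,4-benzoquinone; 2 1,3,5-trimethoxybenzene
Product: 6 2,6-dimethoxy-3,5-bis(2,4,6-trimethoxyphenyl)-1,4-benzoquinone, via monoaryl hydroquinone 3 (not isolated), via monoaryl quinone 4 (not isolated), via diaryl hydroquinone 5 (not isolated)
Conditions: 2 (3 equiv), CF3CO2H/CH2Cl2 (1:3), Cu(OAc)2 (10 mol %), O2 (1 atm), 0 °C to rt
Reagents that add atoms: none
Why: Hydrogen bonding and protonation by CF3CO2H at the C1 carbonyl of 1 make C3, its β-carbon, electrophilic; an unsubstituted ring carbon of 2 attacks there, the arenium ion loses a proton and the adduct enolises to hydroquinone 3. The copper/O2 couple, as in copper-catalysed aerobic hydroquinone oxidations, should return 3 to quinone 4, whose remaining C5–H carbon reacts in the same way to give 5, which is oxidised to 6 with water as the only coproduct. The closest known reaction type is the acid-promoted Friedel–Crafts conjugate arylation of quinones by methoxyarenes with in situ dehydrogenation, an oxidative arylation of a quinone C–H bond. No ring closes and no stereocentre forms. The step needs attack at the C–H carbons C3 and C5 and not addition–elimination at the methoxy-bearing C2 and C6: attack at those fully substituted carbons would give a crowded, reversible quaternary adduct, whereas the C3 and C5 adducts aromatise irreversibly, and regioisomers cannot arise because 1 has only these two C–H positions and 2 has three equivalent ones. The excess of 2 keeps the attached rings D and E and the hydroquinone-level intermediates from competing as nucleophiles, and O2 is too weak an oxidant to attack the methoxyarenes.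

**Step 2**
Reactants: 7 5-bromovanillin (3-bromo-4-hydroxy-5-methoxybenzaldehyde); 8 3,5-dimethoxyphenylboronic acid
Product: 9 3-bromo-4-(3,5-dimethoxyphenoxy)-5-methoxybenzaldehyde
Conditions: 8 (2 equiv), Cu(OAc)2 (1.5 equiv), pyridine, 4 Å MS, CH2Cl2, dry air, rt
Reagents that add atoms: none
Why: Chan–Lam–Evans O-arylation, in which the phenoxide of 7 and the aryl group of 8 meet on copper and are joined by reductive elimination at room temperature, a manifold that accepts phenols flanked by ortho halogen and alkoxy groups and leaves the aryl bromide and the aldehyde untouched.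

**Step 3**
Reactants: 9 3-bromo-4-(3,5-dimethoxyphenoxy)-5-methoxybenzaldehyde
Product: 11 3-bromo-4-(3,5-dimethoxyphenoxy)-5-methoxyphenol, via aryl formate 10 (not isolated)
Conditions: mCPBA, CH2Cl2, 0 °C to rt; aq. NaHCO3 wash; then Et3N (cat.), MeOH, rt
Reagents that add atoms: meta-chloroperbenzoic acid (mCPBA), O=C(OO)c1cccc(Cl)c1
Why: Baeyer–Villiger oxidation of an electron-rich benzaldehyde (Dakin-type), in which the ring carrying the para aryloxy donor migrates in the Criegee intermediate to give formate 10, which base-catalysed methanolysis cleaves to the phenol, as is standard for 3-halo-4,5-dialkoxybenzaldehydes.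

**Step 4**
Reactants: 11 3-bromo-4-(3,5-dimethoxyphenoxy)-5-methoxyphenol
Product: 12 1-bromo-2-(3,5-dimethoxyphenoxy)-3,5-dimethoxybenzene
Conditions: MeI, K2CO3, acetone, reflux
Reagents that add atoms: iodomethane, CI
Why: Williamson ether synthesis on an unhindered phenoxide, with no other alkylatable site in 11.

**Step 5**
Reactants: 6 2,6-dimethoxy-3,5-bis(2,4,6-trimethoxyphenyl)-1,4-benzoquinone
Product: 5 2,6-dimethoxy-3,5-bis(2,4,6-trimethoxyphenyl)benzene-1,4-diol
Conditions: Na2S2O4, EtOAc/H2O, rt, argon
Reagents that add atoms: none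
Why: Dithionite reduction of a quinone to its hydroquinone is fast and clean in a two-phase system, and here it supplies from purified 6, immediately before use, the same air-sensitive hydroquinone that passes through step 1.

**Step 6**
Reactants: 5 2,6-dimethoxy-3,5-bis(2,4,6-trimethoxyphenyl)benzene-1,4-diol; 12 1-bromo-2-(3,5-dimethoxyphenoxy)-3,5-dimethoxybenzene
Product: 13 4-[2-(3,5-dimethoxyphenoxy)-3,5-dimethoxyphenoxy]-3,5-dimethoxy-2,6-bis(2,4,6-trimethoxyphenyl)phenol
Conditions: 12 (1.5 equiv), CuI (0.3 equiv), picolinic acid (0.6 equiv), K3PO4 (3 equiv), degassed DMSO, 100 °C, argon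
Reagents that add atoms: none
Why: Ligand-accelerated Ullmann diaryl ether synthesis in the picolinic acid variant used for doubly ortho-substituted phenols and ortho-substituted aryl halides; the C1 hydroxyl, flanked only by two methoxy groups, should be arylated while the C4 hydroxyl, buried between the two perpendicular trimethoxyphenyl rings, should not, and exclusion of oxygen keeps 5 from returning to 6.

**Step 7**
Reactants: 13 4-[2-(3,5-dimethoxyphenoxy)-3,5-dimethoxyphenoxy]-3,5-dimethoxy-2,6-bis(2,4,6-trimethoxyphenyl)phenol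
Product: 14 2-[2-(3,5-dihydroxyphenoxy)-3,5-dihydroxyphenoxy]-4,6-bis(2,4,6-trihydroxyphenyl)benzene-1,3,5-triol (CNP0228669.0)
Conditions: BBr3 (excess), CH2Cl2, −78 °C to rt; then H2O, 0 °C, argon
Reagents that add atoms: none
Why: Boron tribromide cleavage of aryl methyl ethers, in which each methoxy oxygen is complexed and its methyl group is removed by bromide, while the diaryl ether and biaryl bonds offer no such SN2 carbon and should remain.

**Compound list**

1 | 2,6-dimethoxy-1,4-benzoquinone | COC1=CC(=O)C=C(OC)C1=O | starting material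
2 | 1,3,5-trimethoxybenzene | COc1cc(OC)cc(OC)c1 | starting material
3 | 2,6-dimethoxy-3-(2,4,6-trimethoxyphenyl)benzene-1,4-diol | COc1cc(O)c(-c2c(OC)cc(OC)cc2OC)c(OC)c1O | intermediate
4 | 2,6-dimethoxy-3-(2,4,6-trimethoxyphenyl)-1,4-benzoquinone | COC1=CC(=O)C(-c2c(OC)cc(OC)cc2OC)=C(OC)C1=O | intermediate
5 | 2,6-dimethoxy-3,5-bis(2,4,6-trimethoxyphenyl)benzene-1,4-diol | COc1c(O)c(OC)c(-c2c(OC)cc(OC)cc2OC)c(O)c1-c1c(OC)cc(OC)cc1OC | intermediate
6 | 2,6-dimethoxy-3,5-bis(2,4,6-trimethoxyphenyl)-1,4-benzoquinone | COC1=C(-c2c(OC)cc(OC)cc2OC)C(=O)C(-c2c(OC)cc(OC)cc2OC)=C(OC)C1=O | intermediate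
7 | 5-bromovanillin (3-bromo-4-hydroxy-5-methoxybenzaldehyde) | COc1cc(C=O)cc(Br)c1O | starting material
8 | 3,5-dimethoxyphenylboronic acid | COc1cc(OC)cc(B(O)O)c1 | starting material
9 | 3-bromo-4-(3,5-dimethoxyphenoxy)-5-methoxybenzaldehyde | COc1cc(OC)cc(Oc2c(Br)cc(C=O)cc2OC)c1 | intermediate
10 | 3-bromo-4-(3,5-dimethoxyphenoxy)-5-methoxyphenyl formate | COc1cc(OC)cc(Oc2c(Br)cc(OC=O)cc2OC)c1 | intermediate
11 | 3-bromo-4-(3,5-dimethoxyphenoxy)-5-methoxyphenol | COc1cc(OC)cc(Oc2c(Br)cc(O)cc2OC)c1 | intermediate
12 | 1-bromo-2-(3,5-dimethoxyphenoxy)-3,5-dimethoxybenzene | COc1cc(OC)cc(Oc2c(Br)cc(OC)cc2OC)c1 | intermediate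
13 | 4-[2-(3,5-dimethoxyphenoxy)-3,5-dimethoxyphenoxy]-3,5-dimethoxy-2,6-bis(2,4,6-trimethoxyphenyl)phenol | COc1cc(OC)cc(Oc2c(OC)cc(OC)cc2Oc2c(OC)c(-c3c(OC)cc(OC)cc3OC)c(O)c(-c3c(OC)cc(OC)cc3OC)c2OC)c1 | intermediate
14 | 2-[2-(3,5-dihydroxyphenoxy)-3,5-dihydroxyphenoxy]-4,6-bis(2,4,6-trihydroxyphenyl)benzene-1,3,5-triol | Oc1cc(O)cc(Oc2c(O)cc(O)cc2Oc2c(O)c(-c3c(O)cc(O)cc3O)c(O)c(-c3c(O)cc(O)cc3O)c2O)c1 | target

**Totals**

Total step count: 7. Longest linear sequence: 5 steps (7 → 9 → 11 → 12 → 13 → 14, steps 2, 3, 4, 6 and 7).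

**Steps most likely to fail**

Step 1. Reoxidation may lag behind the arylation, so that hydroquinone-level intermediates accumulate and add as nucleophiles to the remaining quinone, or the arene may displace methoxide at C2 or C6 by addition–elimination. The fallback replaces the like-polarity union by a halide/boronic acid pairing. It sets out from 1, which is brominated at both C–H carbons (Br2, AcOH) to 3,5-dibromo-2,6-dimethoxy-1,4-benzoquinone F1. A double Suzuki–Miyaura coupling of F1 with commercial 2,4,6-trimethoxyphenylboronic acid, used in excess (Pd(OAc)2, SPhos, K3PO4, toluene/H2O, 80 °C), would then return to the route at 6.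

Step 6. The electron-rich hydroquinone phenoxide may be oxidised back to the quinone by traces of oxygen under the basic copper conditions, and the coupling between a doubly flanked phenoxide and an ortho-substituted, electron-rich bromide may be slow. The fallback removes the hydroquinone before the coupling:
- It sets out from 5, whose exposed C1 hydroxyl is acylated selectively (pivaloyl chloride, pyridine, CH2Cl2, 0 °C) to 4-hydroxy-2,6-dimethoxy-3,5-bis(2,4,6-trimethoxyphenyl)phenyl pivalate F2.
- The buried C4 hydroxyl is then methylated (MeI, Cs2CO3, DMF) to 2,4,6-trimethoxy-3,5-bis(2,4,6-trimethoxyphenyl)phenyl pivalate F3.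
- Methanolysis (NaOMe, MeOH) frees 2,4,6-trimethoxy-3,5-bis(2,4,6-trimethoxyphenyl)phenol F4, which cannot form a quinone and can therefore be forced with more copper and heat.
- Ullmann coupling of F4 with 12 under the conditions of step 6 gives 2-[2-(3,5-dimethoxyphenoxy)-3,5-dimethoxyphenoxy]-1,3,5-trimethoxy-4,6-bis(2,4,6-trimethoxyphenyl)benzene F5.
- BBr3 as in step 7 cleaves all thirteen methyl ethers of F5, and the route is rejoined at 14.

Step 7. Cleavage of the twelve ethers may stop short, and the free polyphenol may suffer air oxidation or acid-induced dehydrative cyclisation of its 2,2'-dihydroxybiaryl units during isolation. The fallback sets out from 13 and does not isolate the free phenol from the BBr3 mixture. The crude product is acetylated exhaustively (Ac2O, pyridine, DMAP) to the tridecaacetate 2-[2-(3,5-diacetoxyphenoxy)-3,5-diacetoxyphenoxy]-4,6-bis(2,4,6-triacetoxyphenyl)benzene-1,3,5-triyl triacetate F6. F6 is stable and can be purified on silica, with partly methylated material removed. Acid-catalysed methanolysis (HCl in degassed MeOH, argon) then releases the phenols and returns to the route at 14.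

**Further compounds**

F1 | step 1 | 3,5-dibromo-2,6-dimethoxy-1,4-benzoquinone | COC1=C(Br)C(=O)C(Br)=C(OC)C1=O
F2 | step 6 | 4-hydroxy-2,6-dimethoxy-3,5-bis(2,4,6-trimethoxyphenyl)phenyl pivalate | COc1c(OC(=O)C(C)(C)C)c(OC)c(-c2c(OC)cc(OC)cc2OC)c(O)c1-c1c(OC)cc(OC)cc1OC
F3 | step 6 | 2,4,6-trimethoxy-3,5-bis(2,4,6-trimethoxyphenyl)phenyl pivalate | COc1c(OC(=O)C(C)(C)C)c(OC)c(-c2c(OC)cc(OC)cc2OC)c(OC)c1-c1c(OC)cc(OC)cc1OC
F4 | step 6 | 2,4,6-trimethoxy-3,5-bis(2,4,6-trimethoxyphenyl)phenol | COc1c(O)c(OC)c(-c2c(OC)cc(OC)cc2OC)c(OC)c1-c1c(OC)cc(OC)cc1OC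
F5 | step 6 | 2-[2-(3,5-dimethoxyphenoxy)-3,5-dimethoxyphenoxy]-1,3,5-trimethoxy-4,6-bis(2,4,6-trimethoxyphenyl)benzene | COc1cc(OC)cc(Oc2c(OC)cc(OC)cc2Oc2c(OC)c(-c3c(OC)cc(OC)cc3OC)c(OC)c(-c3c(OC)cc(OC)cc3OC)c2OC)c1
F6 | step 7 | 2-[2-(3,5-diacetoxyphenoxy)-3,5-diacetoxyphenoxy]-4,6-bis(2,4,6-triacetoxyphenyl)benzene-1,3,5-triyl triacetate | CC(=O)Oc1cc(OC(C)=O)cc(Oc2c(OC(C)=O)cc(OC(C)=O)cc2Oc2c(OC(C)=O)c(-c3c(OC(C)=O)cc(OC(C)=O)cc3OC(C)=O)c(OC(C)=O)c(-c3c(OC(C)=O)cc(OC(C)=O)cc3OC(C)=O)c2OC(C)=O)c1
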